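Retrosynthesis: the two bromines ortho to the phenol OH groups of rings A and B are removed first. The C4–aryl bond (ring B) and the exocyclic CH–aryl bond (ring A) are then cut together. The carbinol is traced through its ketone to a benzylic CH2, and the butenolide is opened to a 2-benzyllevulinic acid, which is cut at C2 into an aldehyde, Meldrum's acid and chloroacetone.
Enabling feature: butenolide C4 and the exocyclic carbon on C5 bear the same 3-bromo-4-hydroxyphenyl group. Both are sp2 carbons conjugated with the lactone C2=O (β and δ positions), so a (Z)-4-bromo-5-(bromomethylene)butenolide can take up one arylboronic acid twice.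
Forward: ring C enters with the aldehyde and the five-carbon chain is assembled on Meldrum's acid (steps 1–3). Bromination and acid cyclisation close the butenolide, the only ring made (steps 4–5). The benzylic carbon is then oxidised, reduced and protected (steps 6–10), rings B and A are attached in one operation (step 11), and desilylation and bromination finish the route (steps 12–13).
Stereochemistry: the single stereocentre, (S) at the carbinol (O > butenolide C3 > ring C > H), comes from a Corey–Bakshi–Shibata reduction of the aryl butenolidyl ketone in step 9. The Z alkene is set in step 5 and carried through step 11 with retention.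

Key step: step 11

Assumption: in step 9 the butenolide, forced out of the carbonyl plane by its C2 carbonyl and C4 bromine, is taken as the large group and flat ring C as the small one; the catalyst enantiomer that leads to 15 is assigned by a test reaction, and the configuration of 15 would be checked by Mosher ester analysis.

Step 1
Reactants: 1 3,5-dibromo-4-methoxybenzaldehyde; 2 Meldrum's acid (2,2-dimethyl-1,3-dioxane-4,6-dione)
Product: 4 5-(3,5-dibromo-4-methoxybenzyl)-2,2-dimethyl-1,3-dioxane-4,6-dione, via arylidene Meldrum's acid 3 (not isolated)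
Conditions: diethyl 2,6-dimethyl-1,4-dihydropyridine-3,5-dicarboxylate (Hantzsch ester, 1 equiv), L-proline (20 mol %), EtOH, rt
Reagents that add atoms: none
Why: Proline-catalysed Knoevenagel condensation gives the highly electrophilic arylidene 3, which the Hantzsch ester reduces at once by conjugate hydride transfer (three-component reductive alkylation), so that a second Meldrum's acid cannot add and the monobenzyl compound should result.

Step 2
Reactants: 4 5-(3,5-dibromo-4-methoxybenzyl)-2,2-dimethyl-1,3-dioxane-4,6-dione; 5 chloroacetone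
Product: 6 5-(3,5-dibromo-4-methoxybenzyl)-2,2-dimethyl-5-(2-oxopropyl)-1,3-dioxane-4,6-dione
Conditions: K2CO3 (1.5 equiv), DMF, rt to 40 °C
Reagents that add atoms: none
Why: Carbonate removes the acidic C5 proton of 4 and the soft carbanion displaces chloride from the α-chloro ketone in an SN2 C-alkylation, the standard entry to 5,5-disubstituted Meldrum's acids.

Step 3
Reactants: 6 5-(3,5-dibromo-4-methoxybenzyl)-2,2-dimethyl-5-(2-oxopropyl)-1,3-dioxane-4,6-dione
Product: 8 2-(3,5-dibromo-4-methoxybenzyl)-4-oxopentanoic acid (racemic), via substituted malonic acid 7 (not isolated)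
Conditions: 6 M HCl, AcOH, reflux
Reagents that add atoms: water, O
Why: Acid hydrolysis of the cyclic acylal releases acetone and the malonic acid 7, which loses CO2 at reflux as in the malonic ester synthesis of γ-keto acids, while the aryl bromides and the aryl methyl ether tolerate hot aqueous HCl; the C2 stereocentre forms racemic and is erased in step 5.

Step 4
Reactants: 8 2-(3,5-dibromo-4-methoxybenzyl)-4-oxopentanoic acid
Product: 9 3,5-dibromo-2-(3,5-dibromo-4-methoxybenzyl)-4-oxopentanoic acid (racemic mixture of diastereomers, used crude)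
Conditions: Br2 (2.1 equiv), HBr (cat.), CHCl3, 0 °C to rt, dark
Reagents that add atoms: bromine, BrBr
Why: Acid-catalysed α-bromination of the ketone through its two enols puts one bromine on C3 and one on C5, as known for 2-alkyllevulinic acids, ring C being inert because both positions ortho to its methoxy group are filled; the new stereocentres form without control and disappear in step 5.

Step 5
Reactants: 9 3,5-dibromo-2-(3,5-dibromo-4-methoxybenzyl)-4-oxopentanoic acid
Product: 11 (Z)-4-bromo-5-(bromomethylidene)-3-(3,5-dibromo-4-methoxybenzyl)furan-2(5H)-one, via bromo enol lactone 10 (not isolated)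
Conditions: conc. H2SO4, 100–110 °C, 20–30 min, then ice; chromatography
Reagents that add atoms: none
Why: Sulfuric acid-mediated enol lactonisation of the dibromo keto acid closes the five-membered ring to 10 and the hot acid, acting as oxidant as well, dehydrogenates C3–C4, a cyclisation known for brominated 2-alkyllevulinic acids, with the Z-bromomethylene isomer favoured because it keeps the exocyclic bromine away from the C4 bromine.

Step 6
Reactants: 11 (Z)-4-bromo-5-(bromomethylidene)-3-(3,5-dibromo-4-methoxybenzyl)furan-2(5H)-one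
Product: 12 (Z)-4-bromo-3-[bromo(3,5-dibromo-4-methoxyphenyl)methyl]-5-(bromomethylidene)furan-2(5H)-one (racemic)
Conditions: NBS (1.05 equiv), 2,2'-azobis(2-methylpropionitrile) (cat.), PhCF3, reflux, visible light
Reagents that add atoms: N-bromosuccinimide, O=C1CCC(=O)N1Br
Why: Wohl–Ziegler radical bromination takes the CH2 hydrogen because the derived radical is both benzylic and allylic, in line with the side-chain bromination known for 3-alkyl-4-bromo-5-(bromomethylene)furanones; the new stereocentre is racemic.

Step 7
Reactants: 12 (Z)-4-bromo-3-[bromo(3,5-dibromo-4-methoxyphenyl)methyl]-5-(bromomethylidene)furan-2(5H)-one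
Product: 13 (Z)-4-bromo-5-(bromomethylidene)-3-[(3,5-dibromo-4-methoxyphenyl)(hydroxy)methyl]furan-2(5H)-one (racemic)
Conditions: AgNO3 (1.5 equiv), acetone/H2O (4:1), rt, dark
Reagents that add atoms: water, O
Why: Silver-assisted SN1 solvolysis replaces only the sp3 bromide by water, the alkenyl and aryl bromides being inert to silver ion and the acidic medium sparing the base-sensitive bromobutenolide; the carbinol is racemic at this stage.

Step 8
Reactants: 13 (Z)-4-bromo-5-(bromomethylidene)-3-[(3,5-dibromo-4-methoxyphenyl)(hydroxy)methyl]furan-2(5H)-one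
Product: 14 (Z)-4-bromo-5-(bromomethylidene)-3-(3,5-dibromo-4-methoxybenzoyl)furan-2(5H)-one
Conditions: Dess–Martin periodinane (1,1,1-triacetoxy-1,1-dihydro-1,2-benziodoxol-3(1H)-one, 1.3 equiv), CH2Cl2, 0 °C to rt; filtration through silica, used without delay
Reagents that add atoms: none
Why: Dess–Martin oxidation turns the secondary benzylic alcohol into the ketone under neutral, non-aqueous conditions that offer no nucleophile to the very electrophilic C4–Br position, and it erases the racemic centre.

Step 9
Reactants: 14 (Z)-4-bromo-5-(bromomethylidene)-3-(3,5-dibromo-4-methoxybenzoyl)furan-2(5H)-one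
Product: 15 (Z)-4-bromo-5-(bromomethylidene)-3-[(S)-(3,5-dibromo-4-methoxyphenyl)(hydroxy)methyl]furan-2(5H)-one
Conditions: 1-methyl-3,3-diphenyltetrahydro-1H,3H-pyrrolo[1,2-c][1,3,2]oxazaborole (Me-CBS, 20 mol %, enantiomer chosen for the (S) configuration of 15), catecholborane (1.5 equiv), toluene, −78 to −40 °C; pH 7 buffer
Reagents that add atoms: none
Why: Corey–Bakshi–Shibata reduction: the ketone should bind to the ring boron of the catalyst through the lone pair on the side of flat ring C, away from the twisted butenolide, and the catecholborane held on the neighbouring nitrogen then delivers hydride to one face only to set the (S) centre, this mild borane giving 1,2-reduction without touching the lactone or the C–Br bonds.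

Step 10
Reactants: 15 (Z)-4-bromo-5-(bromomethylidene)-3-[(S)-(3,5-dibromo-4-methoxyphenyl)(hydroxy)methyl]furan-2(5H)-one
Product: 16 (Z)-4-bromo-5-(bromomethylidene)-3-[(S)-(tert-butyldimethylsilyloxy)(3,5-dibromo-4-methoxyphenyl)methyl]furan-2(5H)-one
Conditions: TBSOTf (1.3 equiv), 2,6-lutidine (2 equiv), CH2Cl2, −78 to 0 °C
Reagents that add atoms: tert-butyldimethylsilyl triflate, CC(C)(C)[Si](C)(C)OS(=O)(=O)C(F)(F)F
Why: Silylation of the hindered secondary alcohol with the silyl triflate and a non-nucleophilic pyridine base, chosen over imidazole or trialkylamines because these could displace the C4 bromide by addition–elimination, leaves the C–O bond and thus the (S) configuration untouched.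

Step 11
Reactants: 16 (Z)-4-bromo-5-(bromomethylidene)-3-[(S)-(tert-butyldimethylsilyloxy)(3,5-dibromo-4-methoxyphenyl)methyl]furan-2(5H)-one; 17 4-(tert-butyldimethylsilyloxy)phenylboronic acid (2.2 equiv)
Product: 19 (Z)-3-[(S)-(tert-butyldimethylsilyloxy)(3,5-dibromo-4-methoxyphenyl)methyl]-4-[4-(tert-butyldimethylsilyloxy)phenyl]-5-[4-(tert-butyldimethylsilyloxy)benzylidene]furan-2(5H)-one, via C4-monoarylated bromide 18 (not isolated)
Conditions: Pd(PPh3)4 (5 mol %), K3PO4 (4 equiv), toluene/H2O (10:1), 60 °C, argon
Reagents that add atoms: none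
Why: Zerovalent palladium inserts into the C4–Br bond, the β-bromide of the unsaturated lactone, and into the exocyclic (Z)-CH–Br bond, its δ-vinylogue, and each alkenyl bromide complex of divalent palladium takes the aryl group from phosphate-activated 17 and reductively eliminates, so that 18 and then 19 should arise (the order of the two events does not affect the outcome). The reaction type is the Suzuki–Miyaura coupling, known on β-bromobutenolides and on 4-bromo-5-(bromomethylene)furanones. The step closes no ring and creates no stereocentre: the silyl-protected (S) carbinol is a spectator, and the Z geometry is carried over because insertion and reductive elimination at sp2 carbon are stereoretentive, the Z-benzylidene also being the more stable isomer. The selectivity needed is reaction of the two alkenyl bromides ahead of the two aryl bromides of ring C; the former are electron-poor through conjugation with the lactone carbonyl, whereas the latter flank a methoxy group on a ring without any acceptor, so insertion of the PPh3-ligated catalyst there should be slow at 60 °C. Holding 17 to a slight excess over two equivalents and using a base free of fluoride and alcohol should keep ring C, the aryl silyl ethers and the lactone intact. Since 17 has no halogen it cannot oligomerise, and one boron reagent serves both sites because rings A and B are identical.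

Step 12
Reactants: 19 tris-silyl ether from step 11
Product: 20 (Z)-3-[(S)-(3,5-dibromo-4-methoxyphenyl)(hydroxy)methyl]-5-(4-hydroxybenzylidene)-4-(4-hydroxyphenyl)furan-2(5H)-one
Conditions: HF·pyridine, pyridine, THF, 0 °C to rt
Reagents that add atoms: none
Why: Fluoride-induced Si–O cleavage, driven by the strong Si–F bond, removes all three silyl groups, and the pyridine buffer avoids both phenoxide formation and acid ionisation of the carbinol, which is benzylic to ring C and vinylogously benzylic to ring B, so the (S) centre should be kept.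

Step 13
Reactants: 20 (Z)-3-[(S)-(3,5-dibromo-4-methoxyphenyl)(hydroxy)methyl]-5-(4-hydroxybenzylidene)-4-(4-hydroxyphenyl)furan-2(5H)-one
Product: 21 (Z)-5-(3-bromo-4-hydroxybenzylidene)-4-(3-bromo-4-hydroxyphenyl)-3-[(S)-(3,5-dibromo-4-methoxyphenyl)(hydroxy)methyl]furan-2(5H)-one (target)
Conditions: NBS (2.0 equiv, in portions), MeCN, −20 to 0 °C, dark
Reagents that add atoms: N-bromosuccinimide, O=C1CCC(=O)N1Br
Why: Electrophilic aromatic bromination: only the two free phenol rings are activated, their para positions are blocked so attack falls ortho to OH, and the first bromine lowers the reactivity of its ring enough that one equivalent per ring should stop at the monobromide, while the neutral medium leaves the ionisable carbinol and the Z alkene alone.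

Compound list
1 | 3,5-dibromo-4-methoxybenzaldehyde | COc1c(Br)cc(C=O)cc1Br | starting material
2 | Meldrum's acid (2,2-dimethyl-1,3-dioxane-4,6-dione) | CC1(C)OC(=O)CC(=O)O1 | starting material
3 | 5-(3,5-dibromo-4-methoxybenzylidene)-2,2-dimethyl-1,3-dioxane-4,6-dione | COc1c(Br)cc(C=C2C(=O)OC(C)(C)OC2=O)cc1Br | intermediate
4 | 5-(3,5-dibromo-4-methoxybenzyl)-2,2-dimethyl-1,3-dioxane-4,6-dione | COc1c(Br)cc(CC2C(=O)OC(C)(C)OC2=O)cc1Br | intermediate
5 | chloroacetone | CC(=O)CCl | starting material
6 | 5-(3,5-dibromo-4-methoxybenzyl)-2,2-dimethyl-5-(2-oxopropyl)-1,3-dioxane-4,6-dione | COc1c(Br)cc(CC2(CC(C)=O)C(=O)OC(C)(C)OC2=O)cc1Br | intermediate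
7 | 2-(3,5-dibromo-4-methoxybenzyl)-2-(2-oxopropyl)malonic acid | COc1c(Br)cc(CC(CC(C)=O)(C(=O)O)C(=O)O)cc1Br | intermediate
8 | 2-(3,5-dibromo-4-methoxybenzyl)-4-oxopentanoic acid (racemic) | COc1c(Br)cc(CC(CC(C)=O)C(=O)O)cc1Br | intermediate
9 | 3,5-dibromo-2-(3,5-dibromo-4-methoxybenzyl)-4-oxopentanoic acid (racemic, diastereomer mixture) | COc1c(Br)cc(CC(C(Br)C(=O)CBr)C(=O)O)cc1Br | intermediate
10 | (Z)-4-bromo-5-(bromomethylidene)-3-(3,5-dibromo-4-methoxybenzyl)dihydrofuran-2(3H)-one (racemic, diastereomer mixture) | COc1c(Br)cc(CC2C(Br)/C(=C/Br)OC2=O)cc1Br | intermediate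
11 | (Z)-4-bromo-5-(bromomethylidene)-3-(3,5-dibromo-4-methoxybenzyl)furan-2(5H)-one | COc1c(Br)cc(CC2=C(Br)/C(=C/Br)OC2=O)cc1Br | intermediate
12 | (Z)-4-bromo-3-[bromo(3,5-dibromo-4-methoxyphenyl)methyl]-5-(bromomethylidene)furan-2(5H)-one (racemic) | COc1c(Br)cc(C(Br)C2=C(Br)/C(=C/Br)OC2=O)cc1Br | intermediate
13 | (Z)-4-bromo-5-(bromomethylidene)-3-[(3,5-dibromo-4-methoxyphenyl)(hydroxy)methyl]furan-2(5H)-one (racemic) | COc1c(Br)cc(C(O)C2=C(Br)/C(=C/Br)OC2=O)cc1Br | intermediate
14 | (Z)-4-bromo-5-(bromomethylidene)-3-(3,5-dibromo-4-methoxybenzoyl)furan-2(5H)-one | COc1c(Br)cc(C(=O)C2=C(Br)/C(=C/Br)OC2=O)cc1Br | intermediate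
15 | (Z)-4-bromo-5-(bromomethylidene)-3-[(S)-(3,5-dibromo-4-methoxyphenyl)(hydroxy)methyl]furan-2(5H)-one | COc1c(Br)cc([C@H](O)C2=C(Br)/C(=C/Br)OC2=O)cc1Br | intermediate
16 | (Z)-4-bromo-5-(bromomethylidene)-3-[(S)-(tert-butyldimethylsilyloxy)(3,5-dibromo-4-methoxyphenyl)methyl]furan-2(5H)-one | COc1c(Br)cc([C@H](O[Si](C)(C)C(C)(C)C)C2=C(Br)/C(=C/Br)OC2=O)cc1Br | intermediate
17 | 4-(tert-butyldimethylsilyloxy)phenylboronic acid | CC(C)(C)[Si](C)(C)Oc1ccc(B(O)O)cc1 | starting material
18 | (Z)-5-(bromomethylidene)-3-[(S)-(tert-butyldimethylsilyloxy)(3,5-dibromo-4-methoxyphenyl)methyl]-4-[4-(tert-butyldimethylsilyloxy)phenyl]furan-2(5H)-one | COc1c(Br)cc([C@H](O[Si](C)(C)C(C)(C)C)C2=C(c3ccc(O[Si](C)(C)C(C)(C)C)cc3)/C(=C/Br)OC2=O)cc1Br | intermediate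
19 | (Z)-3-[(S)-(tert-butyldimethylsilyloxy)(3,5-dibromo-4-methoxyphenyl)methyl]-4-[4-(tert-butyldimethylsilyloxy)phenyl]-5-[4-(tert-butyldimethylsilyloxy)benzylidene]furan-2(5H)-one | COc1c(Br)cc([C@H](O[Si](C)(C)C(C)(C)C)C2=C(c3ccc(O[Si](C)(C)C(C)(C)C)cc3)/C(=C/c3ccc(O[Si](C)(C)C(C)(C)C)cc3)OC2=O)cc1Br | intermediate
20 | (Z)-3-[(S)-(3,5-dibromo-4-methoxyphenyl)(hydroxy)methyl]-5-(4-hydroxybenzylidene)-4-(4-hydroxyphenyl)furan-2(5H)-one | COc1c(Br)cc([C@H](O)C2=C(c3ccc(O)cc3)/C(=C/c3ccc(O)cc3)OC2=O)cc1Br | intermediate
21 | (Z)-5-(3-bromo-4-hydroxybenzylidene)-4-(3-bromo-4-hydroxyphenyl)-3-[(S)-(3,5-dibromo-4-methoxyphenyl)(hydroxy)methyl]furan-2(5H)-one | COc1c(Br)cc([C@H](O)C2=C(c3ccc(O)c(Br)c3)/C(=C/c3ccc(O)c(Br)c3)OC2=O)cc1Br | target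

Total step count: 13. Longest linear sequence: 13 steps, from 1 to 21; compounds 2, 5 and 17 are purchased.

Steps most likely to fail

Step 5. In hot concentrated acid ring C may be sulfonated, its methyl ether may be cleaved, or the carboxylic acid may close onto ring C by Friedel–Crafts acylation. Part of the material may also drain into the 5-(dibromomethylene) isomer. The fallback sets out from 1, comes back at 11 and replaces steps 1–5. It takes the butenolide from a tetronic acid, so no strong acid is needed.
- Aldehyde 1, purchased 5-methyltetronic acid (CC1OC(=O)C=C1O), Hantzsch ester and L-proline would give, by the reductive alkylation of step 1, 3-(3,5-dibromo-4-methoxybenzyl)-4-hydroxy-5-methylfuran-2(5H)-one F1.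
- Oxalyl bromide and DMF in CH2Cl2 convert this vinylogous acid into 4-bromo-3-(3,5-dibromo-4-methoxybenzyl)-5-methylfuran-2(5H)-one F2.
- TBSOTf and Et3N deprotonate C5 and give tert-butyl{[4-bromo-3-(3,5-dibromo-4-methoxybenzyl)-5-methylfuran-2-yl]oxy}dimethylsilane F3.
- NBS at −78 °C attacks this silyloxyfuran at C5 to give 4,5-dibromo-3-(3,5-dibromo-4-methoxybenzyl)-5-methylfuran-2(5H)-one F4.
- Et3N removes HBr from F4 to leave 4-bromo-3-(3,5-dibromo-4-methoxybenzyl)-5-methylidenefuran-2(5H)-one F5.
- Br2 adds to the exocyclic alkene to give 4,5-dibromo-5-(bromomethyl)-3-(3,5-dibromo-4-methoxybenzyl)furan-2(5H)-one F6.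
- A second dehydrobromination with Et3N leads to 11. The Z isomer is favoured because it avoids contact between the two vinylic bromines.

Step 9. Facial discrimination may be poor because both groups on the carbonyl carbon are sp2 and of similar bulk. Hydride may also be delivered in conjugate fashion to C4 with loss of bromide. The fallback sets out from 13, comes back at 15 and makes steps 8 and 9 unnecessary. It uses acylative kinetic resolution in place of asymmetric reduction.
- Racemic 13 would be treated with about half an equivalent of isobutyric anhydride and iPr2NEt.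
- The catalyst is the isothiourea 3-isopropyl-2-phenyl-3,4-dihydro-2H-benzo[4,5]thiazolo[3,2-a]pyrimidine, in the enantiomeric form that acylates the (R)-alcohol faster. This catalyst class is known to tell an aryl from an alkenyl group on a secondary carbinol.
- The (R)-alcohol is converted into (Z)-4-bromo-5-(bromomethylidene)-3-[(R)-(3,5-dibromo-4-methoxyphenyl)(isobutyryloxy)methyl]furan-2(5H)-one F7.
- The unreacted (S)-alcohol 15 is separated by chromatography and goes on to step 10.

Step 13. The two phenol rings may differ in reactivity, so that one ring takes up two bromines before the other has reacted, and statistical under- and over-bromination may occur. The fallback sets out from 16, comes back at 21 and replaces steps 11–13. It brings the bromines in with the boron partner, and the same two C–aryl bonds are formed.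
- Purchased 2-bromo-4-iodophenol is silylated (TBSCl, imidazole) to (2-bromo-4-iodophenoxy)(tert-butyl)dimethylsilane F8.
- Selective iodine–magnesium exchange with iPrMgCl·LiCl at −40 °C, then B(OMe)3 and mild acid, give [3-bromo-4-(tert-butyldimethylsilyloxy)phenyl]boronic acid F9.
- The twofold coupling of 16 with F9 under the conditions of step 11 relies on the same preference for conjugated alkenyl bromides over electron-rich, ortho-oxygenated aryl bromides. It gives (Z)-5-[3-bromo-4-(tert-butyldimethylsilyloxy)benzylidene]-4-[3-bromo-4-(tert-butyldimethylsilyloxy)phenyl]-3-[(S)-(tert-butyldimethylsilyloxy)(3,5-dibromo-4-methoxyphenyl)methyl]furan-2(5H)-one F10.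
- HF·pyridine then gives 21 directly.

Further compounds
F1 | step 5 | 3-(3,5-dibromo-4-methoxybenzyl)-4-hydroxy-5-methylfuran-2(5H)-one (racemic) | COc1c(Br)cc(CC2=C(O)C(C)OC2=O)cc1Br
F2 | step 5 | 4-bromo-3-(3,5-dibromo-4-methoxybenzyl)-5-methylfuran-2(5H)-one (racemic) | COc1c(Br)cc(CC2=C(Br)C(C)OC2=O)cc1Br
F3 | step 5 | tert-butyl{[4-bromo-3-(3,5-dibromo-4-methoxybenzyl)-5-methylfuran-2-yl]oxy}dimethylsilane | COc1c(Br)cc(Cc2c(Br)c(C)oc2O[Si](C)(C)C(C)(C)C)cc1Br
F4 | step 5 | 4,5-dibromo-3-(3,5-dibromo-4-methoxybenzyl)-5-methylfuran-2(5H)-one (racemic) | COc1c(Br)cc(CC2=C(Br)C(C)(Br)OC2=O)cc1Br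
F5 | step 5 | 4-bromo-3-(3,5-dibromo-4-methoxybenzyl)-5-methylidenefuran-2(5H)-one | COc1c(Br)cc(CC2=C(Br)C(=C)OC2=O)cc1Br
F6 | step 5 | 4,5-dibromo-5-(bromomethyl)-3-(3,5-dibromo-4-methoxybenzyl)furan-2(5H)-one (racemic) | COc1c(Br)cc(CC2=C(Br)C(Br)(CBr)OC2=O)cc1Br
F7 | step 9 | (Z)-4-bromo-5-(bromomethylidene)-3-[(R)-(3,5-dibromo-4-methoxyphenyl)(isobutyryloxy)methyl]furan-2(5H)-one | COc1c(Br)cc([C@@H](OC(=O)C(C)C)C2=C(Br)/C(=C/Br)OC2=O)cc1Br
F8 | step 13 | (2-bromo-4-iodophenoxy)(tert-butyl)dimethylsilane | CC(C)(C)[Si](C)(C)Oc1ccc(I)cc1Br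
F9 | step 13 | [3-bromo-4-(tert-butyldimethylsilyloxy)phenyl]boronic acid | CC(C)(C)[Si](C)(C)Oc1ccc(B(O)O)cc1Br
F10 | step 13 | (Z)-5-[3-bromo-4-(tert-butyldimethylsilyloxy)benzylidene]-4-[3-bromo-4-(tert-butyldimethylsilyloxy)phenyl]-3-[(S)-(tert-butyldimethylsilyloxy)(3,5-dibromo-4-methoxyphenyl)methyl]furan-2(5H)-one | COc1c(Br)cc([C@H](O[Si](C)(C)C(C)(C)C)C2=C(c3ccc(O[Si](C)(C)C(C)(C)C)c(Br)c3)/C(=C/c3ccc(O[Si](C)(C)C(C)(C)C)c(Br)c3)OC2=O)cc1Br
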